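**Retrosynthetic overview** (prostanoid numbering: ester carbon = C1, ring carbons C8–C12)
1. Target ⇐ bicyclic 5,7-diol; both acetates go on last.
2. Ring B (tetrahydrofuran) ⇐ C6–O12 bond: osmium-catalysed oxidative cyclisation of the C12/C7 1,3-diol onto the (E)-C5=C6 alkene, which also installs the C5 hydroxyl and sets C5 and C6.
3. C7–C8 bond ⇐ anti aldol of the dianion of (R)-2-chloro-4-hydroxy-4-octenylcyclopentenone with methyl (E)-7-oxohept-5-enoate (from cross-metathesis).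
4. Chlorohydroxycyclopentenone ⇐ (S)-4-silyloxycyclopentenone: Z-octenylbarium 1,2-addition (C12), desilylation and allylic oxidation (carbonyl transposition), epoxidation/HCl/elimination (C10–Cl).
5. Ring order: ring A (cyclopentenone) is bought in and kept; ring B is closed in the penultimate step by the C–O bond formation.

Assumption: the target is the (5R,6S,7S,8S,12R,14Z) isomer that the SMILES encodes; locants in the text use the prostanoid numbering above.

**Step 1**
Reactants: 1 methyl hex-5-enoate; 2 (E)-but-2-enal (crotonaldehyde)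
Product: 3 methyl (5E)-7-oxohept-5-enoate
Conditions: (H2IMes)Cl2Ru(=CH-C6H4-2-OiPr) (second-generation Hoveyda–Grubbs catalyst, 2 mol %), 2 (5 equiv), CH2Cl2, 40 °C
Reagents that add atoms: none
Why: Olefin cross-metathesis of the terminal alkene with excess crotonaldehyde releases propene and gives the conjugated enal as the favoured E isomer, with the ester untouched.

**Step 2**
Reactants: 4 (2Z)-oct-2-en-1-ol
Product: 5 (2Z)-1-chlorooct-2-ene
Conditions: N-chlorosuccinimide, Me2S, CH2Cl2, −20 → 0 °C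
Reagents that add atoms: N-chlorosuccinimide, O=C1CCC(=O)N1Cl
Why: Corey–Kim chlorination delivers chloride by SN2 at the primary carbon, so there is no allylic transposition and the Z geometry is kept.

**Step 3**
Reactants: 5 (2Z)-1-chlorooct-2-ene; 6 (4S)-4-[(tert-butyldimethylsilyl)oxy]cyclopent-2-en-1-one
Product: 8 (1R,4S)-4-[(tert-butyldimethylsilyl)oxy]-1-[(2Z)-oct-2-en-1-yl]cyclopent-2-en-1-ol, via octenylbarium chloride 7 (not isolated)
Conditions: BaI2, lithium biphenylide Li(C12H10) (2 equiv), THF, rt; then 5, −78 °C; then 6, −78 °C; aq NH4Cl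
Reagents that add atoms: none
Why: Allylic barium reagents keep their Z geometry at −78 °C and add to ketones through the α-carbon in a 1,2-manner (α-selective allylation), and attack anti to the C4 silyloxy group sets the quaternary carbinol (future C12) as R.

**Step 4**
Reactants: 8 (1R,4S)-4-[(tert-butyldimethylsilyl)oxy]-1-[(2Z)-oct-2-en-1-yl]cyclopent-2-en-1-ol
Product: 9 (1R,4S)-1-[(2Z)-oct-2-en-1-yl]cyclopent-2-ene-1,4-diol
Conditions: Bu4NF, THF, 0 °C → rt
Reagents that add atoms: none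
Why: Fluoride-induced desilylation of the secondary silyl ether touches no stereocentre.

**Step 5**
Reactants: 9 (1R,4S)-1-[(2Z)-oct-2-en-1-yl]cyclopent-2-ene-1,4-diol
Product: 10 (4R)-4-hydroxy-4-[(2Z)-oct-2-en-1-yl]cyclopent-2-en-1-one
Conditions: MnO2 (activated, excess), CH2Cl2, rt
Reagents that add atoms: none
Why: Allylic oxidation with MnO2 takes only the secondary allylic alcohol (the tertiary one cannot be oxidised), which transposes the carbonyl and leaves C12 as the only stereocentre.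

**Step 6**
Reactants: 10 (4R)-4-hydroxy-4-[(2Z)-oct-2-en-1-yl]cyclopent-2-en-1-one
Product: 11 (1R,4R,5S)-4-hydroxy-4-[(2Z)-oct-2-en-1-yl]-6-oxabicyclo[3.1.0]hexan-2-one
Conditions: 30% aq H2O2, NaOH (cat.), MeOH, 0 °C
Reagents that add atoms: hydrogen peroxide, OO
Why: Weitz–Scheffer nucleophilic epoxidation attacks only the electron-poor enone double bond (the isolated Z alkene is inert), syn to the tertiary hydroxyl; the two new centres are erased in step 7.

**Step 7**
Reactants: 11 (1R,4R,5S)-4-hydroxy-4-[(2Z)-oct-2-en-1-yl]-6-oxabicyclo[3.1.0]hexan-2-one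
Product: 14 (4R)-2-chloro-4-hydroxy-4-[(2Z)-oct-2-en-1-yl]cyclopent-2-en-1-one, via chlorohydrin 12 (not isolated), via mesylate 13 (not isolated)
Conditions: HCl (2 M in Et2O, 1.2 equiv), THF, 0 °C; then Et3N, MsCl (1.2 equiv), 0 °C
Reagents that add atoms: hydrogen chloride, Cl
Why: Chloride opens the protonated epoxy ketone at the α-carbon (SN2), then selective mesylation of the secondary hydroxyl and E1cB elimination through the doubly activated α-hydrogen give the 2-chloroenone regiospecifically, leaving the tertiary alcohol alone.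

**Step 8**
Reactants: 14 (4R)-2-chloro-4-hydroxy-4-[(2Z)-oct-2-en-1-yl]cyclopent-2-en-1-one; 3 methyl (5E)-7-oxohept-5-enoate
Product: 16 methyl (5E,7R)-7-[(1S,5R)-3-chloro-5-hydroxy-5-[(2Z)-oct-2-en-1-yl]-2-oxocyclopent-3-en-1-yl]-7-hydroxyhept-5-enoate, via dilithium dianion 15 (not isolated)
Conditions: LiN(SiMe3)2 (2.2 equiv), THF, −78 °C; then 3, −78 °C; aq NH4Cl at −78 °C
Reagents that add atoms: none
Why: Aldol addition of the ring-locked E lithium enolate through a closed Zimmerman–Traxler transition state gives the 7,8-anti adduct, and the aldehyde enters on the ring face that carries the lithium alkoxide (which can bind it) and is opposite the octenyl group, so C8 (S) and C7 are set with the side chain cis to the C12 oxygen; an oxide is no leaving group, so the enolate does not β-eliminate.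

**Step 9**
Reactants: 16 methyl (5E,7R)-7-[(1S,5R)-3-chloro-5-hydroxy-5-[(2Z)-oct-2-en-1-yl]-2-oxocyclopent-3-en-1-yl]-7-hydroxyhept-5-enoate
Product: 19 methyl (5R)-5-[(2S,3S,3aS,6aR)-5-chloro-3-hydroxy-6a-[(2Z)-oct-2-en-1-yl]-4-oxo-3,3a,4,6a-tetrahydro-2H-cyclopenta[b]furan-2-yl]-5-hydroxypentanoate, via hexavalent osmium diolate 17 (not isolated), via tetravalent osmium ester 18 (not isolated)
Conditions: K2OsO2(OH)4 (5 mol %), pyridine N-oxide (2.5 equiv), citric acid (0.75 equiv), Cu(OTf)2 (0.5 equiv), MeCN/aq phosphate buffer (pH 6.5), 50 °C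
Reagents that add atoms: pyridine N-oxide, [O-][n+]1ccccc1
Why: Proposed new method: a 1,3-diol-anchored osmium oxidative cyclisation – the cis-disposed C12 and C7 hydroxyls bind the dioxo-osmium centre as the six-membered diolate 17, the acid additives make the oxo ligand electrophilic, and the O12–Os=O unit adds suprafacially across the 5-exo-positioned C5=C6 bond, so O12–C6 and O–C5 form on one face of the E alkene (5,6-syn, C5 R) while the C7–O–Os anchor holds C5 on the face of the new ring that carries O7 (C6 S, cis-fused ring B); hydrolysis of ester 18 frees 19 and pyridine N-oxide returns tetravalent osmium to the hexavalent state, which is not expected to dihydroxylate the isolated Z alkene; the closest known reaction type is the osmium-catalysed oxidative cyclisation of 1,2-diols onto alkenes to cis-tetrahydrofurans (related to the permanganate oxidative cyclisation of 1,5-dienes), and what is new is the 1,3-diol anchor whose carbinol carbon lies inside the ring being formed, with a tertiary alkoxide as the ring oxygen.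

**Step 10**
Reactants: 19 methyl (5R)-5-[(2S,3S,3aS,6aR)-5-chloro-3-hydroxy-6a-[(2Z)-oct-2-en-1-yl]-4-oxo-3,3a,4,6a-tetrahydro-2H-cyclopenta[b]furan-2-yl]-5-hydroxypentanoate
Product: 20 methyl (5R)-5-acetoxy-5-[(2S,3S,3aS,6aR)-3-acetoxy-5-chloro-6a-[(2Z)-oct-2-en-1-yl]-4-oxo-3,3a,4,6a-tetrahydro-2H-cyclopenta[b]furan-2-yl]pentanoate
Conditions: Ac2O, pyridine, DMAP (5 mol %), CH2Cl2, 0 °C
Reagents that add atoms: acetic anhydride, CC(=O)OC(C)=O
Why: O-Acetylation (nucleophilic acyl substitution) of both secondary alcohols goes with retention, and a short reaction at 0 °C avoids E1cB loss of the C7 acetate.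

**Compound list**
1 | methyl hex-5-enoate | C=CCCCC(=O)OC | starting material
2 | (E)-but-2-enal | C/C=C/C=O | starting material
3 | methyl (5E)-7-oxohept-5-enoate | O=C/C=C/CCCC(=O)OC | intermediate
4 | (2Z)-oct-2-en-1-ol | CCCCC/C=C\CO | starting material
5 | (2Z)-1-chlorooct-2-ene | CCCCC/C=C\CCl | intermediate
6 | (4S)-4-[(tert-butyldimethylsilyl)oxy]cyclopent-2-en-1-one | O=C1C=C[C@@H](O[Si](C)(C)C(C)(C)C)C1 | starting material
7 | (2Z)-oct-2-en-1-ylbarium chloride (formed in the flask) | CCCCC/C=C\C[Ba]Cl | intermediate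
8 | (1R,4S)-4-[(tert-butyldimethylsilyl)oxy]-1-[(2Z)-oct-2-en-1-yl]cyclopent-2-en-1-ol | CCCCC/C=C\C[C@]1(O)C=C[C@@H](O[Si](C)(C)C(C)(C)C)C1 | intermediate
9 | (1R,4S)-1-[(2Z)-oct-2-en-1-yl]cyclopent-2-ene-1,4-diol | CCCCC/C=C\C[C@]1(O)C=C[C@@H](O)C1 | intermediate
10 | (4R)-4-hydroxy-4-[(2Z)-oct-2-en-1-yl]cyclopent-2-en-1-one | CCCCC/C=C\C[C@]1(O)C=CC(=O)C1 | intermediate
11 | (1R,4R,5S)-4-hydroxy-4-[(2Z)-oct-2-en-1-yl]-6-oxabicyclo[3.1.0]hexan-2-one | CCCCC/C=C\C[C@]1(O)[C@H]2O[C@H]2C(=O)C1 | intermediate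
12 | (2S,3R,4R)-2-chloro-3,4-dihydroxy-4-[(2Z)-oct-2-en-1-yl]cyclopentan-1-one (formed in the flask) | CCCCC/C=C\C[C@]1(O)[C@@H](O)[C@H](Cl)C(=O)C1 | intermediate
13 | (1R,2S,5R)-2-chloro-5-hydroxy-5-[(2Z)-oct-2-en-1-yl]-3-oxocyclopentyl methanesulfonate (formed in the flask) | CCCCC/C=C\C[C@]1(O)[C@@H](OS(C)(=O)=O)[C@H](Cl)C(=O)C1 | intermediate
14 | (4R)-2-chloro-4-hydroxy-4-[(2Z)-oct-2-en-1-yl]cyclopent-2-en-1-one | CCCCC/C=C\C[C@]1(O)C=C(Cl)C(=O)C1 | intermediate
15 | dilithium salt of 14: lithium alkoxide at the carbinol, lithium enolate towards the ring CH2 (formed in the flask) | CCCCC/C=C\C[C@]1(O[Li])C=C(Cl)C(O[Li])=C1 | intermediate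
16 | methyl (5E,7R)-7-[(1S,5R)-3-chloro-5-hydroxy-5-[(2Z)-oct-2-en-1-yl]-2-oxocyclopent-3-en-1-yl]-7-hydroxyhept-5-enoate | CCCCC/C=C\C[C@]1(O)C=C(Cl)C(=O)[C@H]1[C@H](O)/C=C/CCCC(=O)OC | intermediate
17 | dioxo-osmium diolate of 16, hexavalent osmium bound to O7 and O12 (formed in the flask) | CCCCC/C=C\C[C@]12C=C(Cl)C(=O)[C@H]1[C@@H](/C=C/CCCC(=O)OC)O[Os](=O)(=O)O2 | intermediate
18 | oxo-osmium ester of 19, tetravalent osmium bound to O5 and O7 (formed in the flask) | CCCCC/C=C\C[C@]12C=C(Cl)C(=O)[C@H]1[C@H](O3)[C@H]([C@@H](CCCC(=O)OC)O[Os]3=O)O2 | intermediate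
19 | methyl (5R)-5-[(2S,3S,3aS,6aR)-5-chloro-3-hydroxy-6a-[(2Z)-oct-2-en-1-yl]-4-oxo-3,3a,4,6a-tetrahydro-2H-cyclopenta[b]furan-2-yl]-5-hydroxypentanoate | CCCCC/C=C\C[C@]12C=C(Cl)C(=O)[C@H]1[C@H](O)[C@H]([C@@H](CCCC(=O)OC)O)O2 | intermediate
20 | methyl (5R)-5-acetoxy-5-[(2S,3S,3aS,6aR)-3-acetoxy-5-chloro-6a-[(2Z)-oct-2-en-1-yl]-4-oxo-3,3a,4,6a-tetrahydro-2H-cyclopenta[b]furan-2-yl]pentanoate | CCCCC/C=C\C[C@]12C=C(Cl)C(=O)[C@H]1[C@H](OC(C)=O)[C@H]([C@@H](CCCC(=O)OC)OC(C)=O)O2 | target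

**Step count:** 10 steps in total. Longest linear sequence: 9 steps (steps 2–10, from 4).

**Three steps most likely to fail**

Step 9 (the proposed new cyclisation). A 1,3-diolate may hold osmium too weakly, the compact cage required for the addition may be too strained, or the acid additives may dehydrate the β-hydroxy ketone. The fallback uses known chemistry, sets out from 16 and returns at 20. Iodoetherification of 16 (I2, NaHCO3, MeCN, 0 °C; 5-exo, anti addition, kinetic cis-2,3 control by the allylic hydroxyl) gives methyl (5S)-5-[(2R,3S,3aS,6aR)-5-chloro-3-hydroxy-6a-[(2Z)-oct-2-en-1-yl]-4-oxo-3,3a,4,6a-tetrahydro-2H-cyclopenta[b]furan-2-yl]-5-iodopentanoate F1. Acetylation (Ac2O, pyridine, 0 °C) gives its 3-acetate F2. Woodward-type solvolysis (AgOAc, wet AcOH) removes iodide with anchimeric help from the cis C7 acetate, so C5 is inverted and the oxygen arrives syn to O6; water then gives the monoacetates, the 5-hydroxy 7-acetate F3 and the 5-acetate 7-alcohol F4. Ac2O/pyridine on the mixture gives 20.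

Step 8 (aldol). The facial selectivity at C8 and the anti selectivity of an unprotected lithium dianion are argued but not proven, and retro-aldol or dehydration can erode the adduct. The fallback sets out from 14 and returns at 16. Silylation (Et3SiOTf, 2,6-lutidine, CH2Cl2, −78 °C) gives (4R)-2-chloro-4-[(2Z)-oct-2-en-1-yl]-4-(triethylsilyloxy)cyclopent-2-en-1-one F5. Its dicyclohexylboron enolate ((c-C6H11)2BCl, Et3N, Et2O, −78 °C) adds to 3 through a tight boron chair (anti aldol) to give methyl (5E,7R)-7-[(1S,5R)-3-chloro-5-[(2Z)-oct-2-en-1-yl]-2-oxo-5-(triethylsilyloxy)cyclopent-3-en-1-yl]-7-hydroxyhept-5-enoate F6. HF·pyridine (THF, 0 °C) removes the silyl group and gives 16.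

Step 3 (allylbarium addition). Active barium is demanding to prepare, and any loss of α-selectivity or Z geometry, or competing enolisation of 6, lowers the yield. The fallback sets out from 6 and returns at 8. Barbier propargylation (propargyl bromide, Zn dust, THF, 0 °C; anti to the silyloxy group) gives (1R,4S)-4-[(tert-butyldimethylsilyl)oxy]-1-(prop-2-yn-1-yl)cyclopent-2-en-1-ol F7. Double deprotonation (n-BuLi, 2.1 equiv, THF/DMPU, −78 → 0 °C) and alkylation of the acetylide with 1-iodopentane gives (1R,4S)-4-[(tert-butyldimethylsilyl)oxy]-1-(oct-2-yn-1-yl)cyclopent-2-en-1-ol F8. Semihydrogenation (H2, Pd/CaCO3 poisoned with Pb(OAc)2, quinoline, EtOAc) gives 8.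

**Further compounds**
F1 | step 9 | methyl (5S)-5-[(2R,3S,3aS,6aR)-5-chloro-3-hydroxy-6a-[(2Z)-oct-2-en-1-yl]-4-oxo-3,3a,4,6a-tetrahydro-2H-cyclopenta[b]furan-2-yl]-5-iodopentanoate | CCCCC/C=C\C[C@]12C=C(Cl)C(=O)[C@H]1[C@H](O)[C@H]([C@H](CCCC(=O)OC)I)O2
F2 | step 9 | methyl (5S)-5-[(2R,3S,3aS,6aR)-3-acetoxy-5-chloro-6a-[(2Z)-oct-2-en-1-yl]-4-oxo-3,3a,4,6a-tetrahydro-2H-cyclopenta[b]furan-2-yl]-5-iodopentanoate | CCCCC/C=C\C[C@]12C=C(Cl)C(=O)[C@H]1[C@H](OC(C)=O)[C@H]([C@H](CCCC(=O)OC)I)O2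
F3 | step 9 | methyl (5R)-5-[(2S,3S,3aS,6aR)-3-acetoxy-5-chloro-6a-[(2Z)-oct-2-en-1-yl]-4-oxo-3,3a,4,6a-tetrahydro-2H-cyclopenta[b]furan-2-yl]-5-hydroxypentanoate | CCCCC/C=C\C[C@]12C=C(Cl)C(=O)[C@H]1[C@H](OC(C)=O)[C@H]([C@@H](CCCC(=O)OC)O)O2
F4 | step 9 | methyl (5R)-5-acetoxy-5-[(2R,3S,3aS,6aR)-5-chloro-3-hydroxy-6a-[(2Z)-oct-2-en-1-yl]-4-oxo-3,3a,4,6a-tetrahydro-2H-cyclopenta[b]furan-2-yl]pentanoate | CCCCC/C=C\C[C@]12C=C(Cl)C(=O)[C@H]1[C@H](O)[C@H]([C@@H](CCCC(=O)OC)OC(C)=O)O2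
F5 | step 8 | (4R)-2-chloro-4-[(2Z)-oct-2-en-1-yl]-4-(triethylsilyloxy)cyclopent-2-en-1-one | CCCCC/C=C\C[C@]1(O[Si](CC)(CC)CC)C=C(Cl)C(=O)C1
F6 | step 8 | methyl (5E,7R)-7-[(1S,5R)-3-chloro-5-[(2Z)-oct-2-en-1-yl]-2-oxo-5-(triethylsilyloxy)cyclopent-3-en-1-yl]-7-hydroxyhept-5-enoate | CCCCC/C=C\C[C@]1(O[Si](CC)(CC)CC)C=C(Cl)C(=O)[C@H]1[C@H](O)/C=C/CCCC(=O)OC
F7 | step 3 | (1R,4S)-4-[(tert-butyldimethylsilyl)oxy]-1-(prop-2-yn-1-yl)cyclopent-2-en-1-ol | C#CC[C@]1(O)C=C[C@@H](O[Si](C)(C)C(C)(C)C)C1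
F8 | step 3 | (1R,4S)-4-[(tert-butyldimethylsilyl)oxy]-1-(oct-2-yn-1-yl)cyclopent-2-en-1-ol | CCCCCC#CC[C@]1(O)C=C[C@@H](O[Si](C)(C)C(C)(C)C)C1
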